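**Assumption:** the stereocentre is (S) as read from the SMILES (isopropenyl > CH2–CH= > CH2–CH2 > H), which is the configuration of C4 of (S)-(−)-limonene. (S)-Limonene, phosphonate 4, bromide 17 and isopropenylmagnesium bromide are taken as catalogue chemicals. The key step (step 4) is a proposed reaction, not a literature one.

## Retrosynthetic overview

1. Target ⇒ allyl ester 22 ⇒ aldehyde 16 + ester-stabilised ylide 21 (E-selective Wittig for the enoic acid C=C, then Pd deallylation).
2. 16 ⇒ aldehyde 12 by Grignard addition, Eschenmoser–Claisen rearrangement (sets the E trisubstituted alkene) and amide-to-aldehyde reduction.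
3. 12 ⇒ (S)-limonene 8 + (E)-α-bromoenoate 7: the CH2–C(sp2) bond next to the Z enoate is made in one light-driven nickel step after ozonolytic opening of the limonene ring.
4. 7 ⇒ 3-(furan-3-yl)propanal 3 (Heck from 3-bromofuran) + bromophosphonate 6.
5. No ring is formed: the furan is bought and the only carbocycle (limonene) is opened; the single stereocentre is C4 of 8 and is never touched.

## Route

**Step 1**
Reactants: 1 3-bromofuran; 2 prop-2-en-1-ol
Product: 3 3-(furan-3-yl)propanal
Conditions: Pd(OAc)2 (3 mol %), n-Bu4NCl, NaHCO3, DMF, 80 °C, sealed tube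
Reagents that add atoms: none
Why: Heck arylation of allyl alcohol (Jeffery conditions); β-hydride elimination towards the carbinol gives the enol, which tautomerises to the aldehyde.

**Step 2**
Reactants: 4 methyl 2-[bis(2,2,2-trifluoroethoxy)phosphoryl]acetate
Product: 6 methyl 2-[bis(2,2,2-trifluoroethoxy)phosphoryl]-2-bromoacetate (racemic), via gem-dibromide 5 (not isolated)
Conditions: NaH (2.2 equiv), Br2 (2.1 equiv), THF, 0 °C; crude 5, SnCl2·2H2O (1.0 equiv), EtOH/H2O, 0 °C
Reagents that add atoms: bromine, BrBr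
Why: exhaustive enolate bromination followed by selective halophilic monoreduction with divalent tin avoids the mono/di mixtures of direct monobromination; the C–Br centre is racemic and is erased in step 3.

**Step 3**
Reactants: 3 3-(furan-3-yl)propanal; 6 methyl 2-[bis(2,2,2-trifluoroethoxy)phosphoryl]-2-bromoacetate
Product: 7 methyl (2E)-2-bromo-5-(furan-3-yl)pent-2-enoate
Conditions: t-BuOK, 18-crown-6, THF, −78 °C
Reagents that add atoms: none
Why: Horner–Wadsworth–Emmons olefination with a bis(trifluoroethyl) phosphonate (Still–Gennari-type kinetic control) puts the ester cis to the alkyl chain, which for the α-bromo ester is the E isomer.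

**Step 4**
Reactants: 8 (S)-(−)-limonene (2 equiv); 7 methyl (2E)-2-bromo-5-(furan-3-yl)pent-2-enoate
Product: 12 methyl (2Z)-5-(furan-3-yl)-2-[(3S)-5-oxo-3-(prop-1-en-2-yl)pentyl]pent-2-enoate, via hydroperoxy aldehyde 9 (not isolated), via hydroperoxy acetal 10 (not isolated), via coupled acetal 11 (not isolated)
Conditions: O3 (1.0 equiv per 8), CH2Cl2/MeOH 4:1, −78 °C; TsOH·H2O (5 mol %), 0 °C, then NaHCO3, solvent switch to DMA; 7, NiBr2·glyme (10 mol %), 4,4'-di-tert-butyl-2,2'-bipyridine (12 mol %), 4CzIPN (2 mol %), Hantzsch ester (1.5 equiv), NaHCO3, 450 nm LEDs, 15 °C; then 1 M HCl/THF, 23 °C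
Reagents that add atoms: water, O (the aldehyde oxygen of 12); ozone, O=[O+][O-], and methanol, CO (their atoms are present only in intermediates 9 to 11)
Why: Proposed new method: a one-flask dealkenylative C(sp3)–C(sp2) cross-electrophile coupling in which ozone cleaves the more electron-rich ring alkene, the Criegee fragmentation places the carbonyl oxide on the methyl-bearing carbon so that methanol gives the tertiary α-methoxy hydroperoxide (the aldehyde is masked as its dimethyl acetal because the free 5-oxopentyl radical would add reversibly to its own C=O and scramble the two arms), photoreduction (excited Hantzsch ester or reduced 4CzIPN, relayed through low-valent nickel) cleaves the O–O bond, β-scission of the alkoxy radical expels methyl acetate and leaves the primary radical C*–CH2–CH2•, which is captured by the alkenylnickel bromide formed from 7 and reductively eliminated with retention, so the E bromide becomes the Z enoate while the limonene stereocentre is untouched; the closest known reaction types are the divalent-iron-mediated dealkenylative radical functionalisation of ozonolysis-derived α-methoxy hydroperoxides and nickel/photoredox coupling of β-scission-derived alkyl radicals with alkenyl or aryl bromides.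

**Step 5**
Reactants: 12 methyl (2Z)-5-(furan-3-yl)-2-[(3S)-5-oxo-3-(prop-1-en-2-yl)pentyl]pent-2-enoate
Product: 13 methyl (2Z)-5-(furan-3-yl)-2-[(3S)-5-hydroxy-6-methyl-3-(prop-1-en-2-yl)hept-6-en-1-yl]pent-2-enoate (mixture of C5 epimers)
Conditions: CH2=C(CH3)MgBr (1.1 equiv), THF, −78 °C; aq NH4Cl
Reagents that add atoms: isopropenylmagnesium bromide, C=C(C)[Mg]Br
Why: chemoselective Grignard 1,2-addition to the aldehyde at −78 °C (the α-branched conjugated ester is inert); the new carbinol centre forms as a mixture and is erased in step 6.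

**Step 6**
Reactants: 13 methyl (2Z)-5-(furan-3-yl)-2-[(3S)-5-hydroxy-6-methyl-3-(prop-1-en-2-yl)hept-6-en-1-yl]pent-2-enoate
Product: 15 methyl (2Z)-2-[(3S,5E)-9-(dimethylamino)-6-methyl-9-oxo-3-(prop-1-en-2-yl)non-5-en-1-yl]-5-(furan-3-yl)pent-2-enoate, via ketene N,O-acetal 14 (not isolated)
Conditions: CH3C(OMe)2NMe2 (5 equiv), xylenes, 140 °C, MeOH distilled off
Reagents that add atoms: N,N-dimethylacetamide dimethyl acetal, COC(C)(OC)N(C)C
Why: Eschenmoser–Claisen rearrangement; in the chair transition state the chain on the carbinol carbon sits equatorial to avoid the 1,3-diaxial clash with NMe2, so both carbinol epimers give the E trisubstituted alkene.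

**Step 7**
Reactants: 15 methyl (2Z)-2-[(3S,5E)-9-(dimethylamino)-6-methyl-9-oxo-3-(prop-1-en-2-yl)non-5-en-1-yl]-5-(furan-3-yl)pent-2-enoate
Product: 16 methyl (2Z)-5-(furan-3-yl)-2-[(3S,5E)-6-methyl-9-oxo-3-(prop-1-en-2-yl)non-5-en-1-yl]pent-2-enoate
Conditions: Cp2Zr(H)Cl (1.5 equiv), THF, 23 °C, 20 min; H2O
Reagents that add atoms: none
Why: Schwartz-reagent reduction of a tertiary amide: hydrozirconation of the amide C=O gives a zirconated hemiaminal that collapses to the aldehyde on work-up, while esters and the substituted alkenes react far more slowly.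

**Step 8**
Reactants: 17 5-bromo-2-methylpent-2-ene
Product: 18 (4-methylpent-3-en-1-yl)triphenylphosphonium bromide
Conditions: PPh3, MeCN, 82 °C
Reagents that add atoms: triphenylphosphine, c1ccc(cc1)P(c1ccccc1)c1ccccc1
Why: SN2 quaternisation of a primary bromide by triphenylphosphine.

**Step 9**
Reactants: 18 (4-methylpent-3-en-1-yl)triphenylphosphonium bromide
Product: 21 prop-2-en-1-yl 6-methyl-2-(triphenyl-λ5-phosphanylidene)hept-5-enoate, via unstabilised ylide 19 (not isolated), via acylphosphonium chloride 20 (not isolated)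
Conditions: NaHMDS (1.0 equiv), THF, −78 to 0 °C; ClCO2CH2CH=CH2 (1.0 equiv), −78 °C; NaHMDS (1.0 equiv), −78 to 23 °C
Reagents that add atoms: allyl chloroformate, C=CCOC(=O)Cl
Why: Bestmann-type C-acylation of a non-stabilised ylide with a chloroformate, then deprotonation of the acylphosphonium salt, gives the α-branched ester-stabilised ylide.

**Step 10**
Reactants: 16 methyl (2Z)-5-(furan-3-yl)-2-[(3S,5E)-6-methyl-9-oxo-3-(prop-1-en-2-yl)non-5-en-1-yl]pent-2-enoate; 21 prop-2-en-1-yl 6-methyl-2-(triphenyl-λ5-phosphanylidene)hept-5-enoate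
Product: 22 13-methyl 1-prop-2-en-1-yl (2E,6E,9S,12Z)-12-[3-(furan-3-yl)propylidene]-6-methyl-2-(4-methylpent-3-en-1-yl)-9-(prop-1-en-2-yl)trideca-2,6-dienedioate
Conditions: toluene, 90 °C
Reagents that add atoms: none
Why: Wittig olefination with an ester-stabilised ylide gives the E (tiglate-type) enoate with the chain trans to the ester.

**Step 11**
Reactants: 22 13-methyl 1-prop-2-en-1-yl (2E,6E,9S,12Z)-12-[3-(furan-3-yl)propylidene]-6-methyl-2-(4-methylpent-3-en-1-yl)-9-(prop-1-en-2-yl)trideca-2,6-dienedioate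
Product: 23 (2E,6E,9S,12Z)-12-[3-(furan-3-yl)propylidene]-13-methoxy-6-methyl-2-(4-methylpent-3-en-1-yl)-13-oxo-9-(prop-1-en-2-yl)trideca-2,6-dienoic acid (CNP0201108.2)
Conditions: Pd(PPh3)4 (5 mol %), morpholine, THF, 23 °C
Reagents that add atoms: none
Why: Tsuji–Trost deallylation: zerovalent palladium ionises only the allyl ester to a π-allyl complex that morpholine traps, leaving the methyl ester, furan and all alkenes intact.

## Compound list

1 | 3-bromofuran | Brc1ccoc1 | starting material
2 | prop-2-en-1-ol (allyl alcohol) | C=CCO | starting material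
3 | 3-(furan-3-yl)propanal | O=CCCc1ccoc1 | intermediate
4 | methyl 2-[bis(2,2,2-trifluoroethoxy)phosphoryl]acetate | COC(=O)CP(=O)(OCC(F)(F)F)OCC(F)(F)F | starting material
5 | methyl 2-[bis(2,2,2-trifluoroethoxy)phosphoryl]-2,2-dibromoacetate | COC(=O)C(Br)(Br)P(=O)(OCC(F)(F)F)OCC(F)(F)F | intermediate (not isolated)
6 | methyl 2-[bis(2,2,2-trifluoroethoxy)phosphoryl]-2-bromoacetate (racemic) | COC(=O)C(Br)P(=O)(OCC(F)(F)F)OCC(F)(F)F | intermediate
7 | methyl (2E)-2-bromo-5-(furan-3-yl)pent-2-enoate | COC(=O)/C(Br)=C\CCc1ccoc1 | intermediate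
8 | (S)-(−)-limonene, (4S)-1-methyl-4-(prop-1-en-2-yl)cyclohex-1-ene | CC1=CC[C@H](CC1)C(C)=C | starting material
9 | (3S)-6-hydroperoxy-6-methoxy-3-(prop-1-en-2-yl)heptanal (C6 epimers) | C=C(C)[C@H](CC=O)CCC(C)(OC)OO | intermediate (not isolated)
10 | (3S)-6-hydroperoxy-1,1,6-trimethoxy-3-(prop-1-en-2-yl)heptane (C6 epimers) | C=C(C)[C@H](CC(OC)OC)CCC(C)(OC)OO | intermediate (not isolated)
11 | methyl (2Z)-2-[(3S)-5,5-dimethoxy-3-(prop-1-en-2-yl)pentyl]-5-(furan-3-yl)pent-2-enoate | C=C(C)[C@H](CC(OC)OC)CC/C(=C/CCc1ccoc1)C(=O)OC | intermediate (not isolated)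
12 | methyl (2Z)-5-(furan-3-yl)-2-[(3S)-5-oxo-3-(prop-1-en-2-yl)pentyl]pent-2-enoate | C=C(C)[C@H](CC=O)CC/C(=C/CCc1ccoc1)C(=O)OC | intermediate
13 | methyl (2Z)-5-(furan-3-yl)-2-[(3S)-5-hydroxy-6-methyl-3-(prop-1-en-2-yl)hept-6-en-1-yl]pent-2-enoate (C5 epimers) | C=C(C)[C@H](CC(O)C(C)=C)CC/C(=C/CCc1ccoc1)C(=O)OC | intermediate
14 | methyl (2Z)-2-[(3S)-5-{[1-(dimethylamino)ethenyl]oxy}-6-methyl-3-(prop-1-en-2-yl)hept-6-en-1-yl]-5-(furan-3-yl)pent-2-enoate | C=C(C)[C@H](CC(OC(=C)N(C)C)C(C)=C)CC/C(=C/CCc1ccoc1)C(=O)OC | intermediate (not isolated)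
15 | methyl (2Z)-2-[(3S,5E)-9-(dimethylamino)-6-methyl-9-oxo-3-(prop-1-en-2-yl)non-5-en-1-yl]-5-(furan-3-yl)pent-2-enoate | C=C(C)[C@H](C/C=C(\C)CCC(=O)N(C)C)CC/C(=C/CCc1ccoc1)C(=O)OC | intermediate
16 | methyl (2Z)-5-(furan-3-yl)-2-[(3S,5E)-6-methyl-9-oxo-3-(prop-1-en-2-yl)non-5-en-1-yl]pent-2-enoate | C=C(C)[C@H](C/C=C(\C)CCC=O)CC/C(=C/CCc1ccoc1)C(=O)OC | intermediate
17 | 5-bromo-2-methylpent-2-ene | CC(C)=CCCBr | starting material
18 | (4-methylpent-3-en-1-yl)triphenylphosphonium bromide | CC(C)=CCC[P+](c1ccccc1)(c1ccccc1)c1ccccc1.[Br-] | intermediate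
19 | (4-methylpent-3-en-1-ylidene)triphenyl-λ5-phosphane | CC(C)=CCC=P(c1ccccc1)(c1ccccc1)c1ccccc1 | intermediate (not isolated)
20 | {5-methyl-1-[(prop-2-en-1-yloxy)carbonyl]hex-4-en-1-yl}triphenylphosphonium chloride (racemic) | CC(C)=CCC(C(=O)OCC=C)[P+](c1ccccc1)(c1ccccc1)c1ccccc1.[Cl-] | intermediate (not isolated)
21 | prop-2-en-1-yl 6-methyl-2-(triphenyl-λ5-phosphanylidene)hept-5-enoate | CC(C)=CCC(C(=O)OCC=C)=P(c1ccccc1)(c1ccccc1)c1ccccc1 | intermediate
22 | 13-methyl 1-prop-2-en-1-yl (2E,6E,9S,12Z)-12-[3-(furan-3-yl)propylidene]-6-methyl-2-(4-methylpent-3-en-1-yl)-9-(prop-1-en-2-yl)trideca-2,6-dienedioate | C=C(C)[C@H](C/C=C(\C)CC/C=C(\CCC=C(C)C)C(=O)OCC=C)CC/C(=C/CCc1ccoc1)C(=O)OC | intermediate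
23 | (2E,6E,9S,12Z)-12-[3-(furan-3-yl)propylidene]-13-methoxy-6-methyl-2-(4-methylpent-3-en-1-yl)-13-oxo-9-(prop-1-en-2-yl)trideca-2,6-dienoic acid | C=C(C)[C@H](C/C=C(\C)CC/C=C(\CCC=C(C)C)C(=O)O)CC/C(=C/CCc1ccoc1)C(=O)OC | target

## Step count and risks

Total steps: 11. Longest linear sequence: 8 (steps 1, 3, 4, 5, 6, 7, 10, 11).

**Step 4 (the proposed new step) is the most likely to fail.** The weak points are:
- ozone must discriminate the ring alkene from the isopropenyl group, and the Criegee fragmentation must place the hydroperoxide on the methyl-bearing carbon;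
- the tertiary methoxy hydroperoxide must survive the acid-catalysed acetalisation;
- the alkenylnickel intermediate must not lose its geometry through an O-bound allenoate form;
- the primary radical must not add to the β-carbon of 7 instead of being captured by nickel.

The fallback uses only known chemistry. It sets out from 8, which is converted to hydroperoxy acetal 10 exactly as in step 4. Classical redox fragmentation with FeSO4·7H2O and CuCl2 in MeOH (chloride transfer from divalent copper outruns any radical rearrangement) gives (3R)-5-chloro-1,1-dimethoxy-3-(prop-1-en-2-yl)pentane F1. Finkelstein exchange (NaI, acetone, reflux) gives (3R)-5-iodo-1,1-dimethoxy-3-(prop-1-en-2-yl)pentane F2. Alkylation of the sodium salt of phosphonate 4 (NaH, DMF) with F2 gives methyl (5S)-2-[bis(2,2,2-trifluoroethoxy)phosphoryl]-7,7-dimethoxy-5-(prop-1-en-2-yl)heptanoate F3. Still–Gennari olefination of F3 with aldehyde 3 (KHMDS, 18-crown-6, THF, −78 °C) gives the Z enoate acetal 11, and 1 M HCl/THF hydrolyses it; the fallback comes back to the route at 12.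

**Step 1** may suffer from the low reactivity and volatility of 3-bromofuran and from branched Heck isomers. The fallback sets out from 1: bromine–lithium exchange (n-BuLi, THF, −78 °C) and BF3·OEt2-promoted opening of oxetane give 3-(furan-3-yl)propan-1-ol F4, and Dess–Martin oxidation returns to the route at 3.

**Step 7** may over-reduce or hydrozirconate the isopropenyl group. The fallback avoids the amide altogether and sets out from 13: iridium-catalysed O-vinylation ([Ir(cod)Cl]2, Na2CO3, vinyl acetate, toluene, 100 °C) gives methyl (2Z)-2-[(3S)-5-(ethenyloxy)-6-methyl-3-(prop-1-en-2-yl)hept-6-en-1-yl]-5-(furan-3-yl)pent-2-enoate F5, and thermal Claisen rearrangement (toluene, 120 °C) gives the aldehyde directly, coming back at 16. The price is a lower E:Z ratio (about 9:1 expected), so the minor Z isomer would have to be removed on AgNO3-impregnated silica.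

## Further compounds

F1 | step 4 | (3R)-5-chloro-1,1-dimethoxy-3-(prop-1-en-2-yl)pentane | C=C(C)[C@H](CC(OC)OC)CCCl
F2 | step 4 | (3R)-5-iodo-1,1-dimethoxy-3-(prop-1-en-2-yl)pentane | C=C(C)[C@H](CC(OC)OC)CCI
F3 | step 4 | methyl (5S)-2-[bis(2,2,2-trifluoroethoxy)phosphoryl]-7,7-dimethoxy-5-(prop-1-en-2-yl)heptanoate (C2 epimers) | C=C(C)[C@H](CC(OC)OC)CCC(C(=O)OC)P(=O)(OCC(F)(F)F)OCC(F)(F)F
F4 | step 1 | 3-(furan-3-yl)propan-1-ol | OCCCc1ccoc1
F5 | step 7 | methyl (2Z)-2-[(3S)-5-(ethenyloxy)-6-methyl-3-(prop-1-en-2-yl)hept-6-en-1-yl]-5-(furan-3-yl)pent-2-enoate (C5 epimers) | C=C(C)[C@H](CC(OC=C)C(C)=C)CC/C(=C/CCc1ccoc1)C(=O)OC
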